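(The data are calculated with constants of no real substance; the scatter is artificial.)

3 answers are asked of me, and for the short flask I carry one quantity; here are the flasks and the runs.

| flask | solid substrate | partner | remark | time |
|---|---|---|---|---|
| theta | 0.30 M | 1.1 equiv | run made earlier |  |
| gamma | 0.30 M | 1.6 equiv | run made earlier |  |
| east | 0.30 M | 1.40 equiv |  | 1.2 h |
| west | 0.30 M | 0.900 equiv |  | 4.0 h |

| run | time / h | target / % |
|---|---|---|
| theta | 0.333 | 0.8 |
| theta | 0.500 | 0.9 |
| theta | 0.667 | 1.4 |
| theta | 1.00 | 2.8 |
| theta | 1.50 | 8.2 |
| theta | 2.50 | 18.5 |
| theta | 4.00 | 35.9 |
| gamma | 0.333 | 1.0 |
| gamma | 0.500 | 0.8 |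
| gamma | 0.667 | 2.6 |
| gamma | 1.00 | 3.4 |
| gamma | 1.50 | 9.1 |
| gamma | 2.50 | 21.5 |
| gamma | 4.00 | 41.5 |

(standard deviation of a reading: 0.5 percentage points)

- as a solid, counted per litre of solution: solid substrate
- at the start none of the solid substrate is in solution
- what has only dissolved of solid substrate counts as not reacted

- which one finishes higher in amount of target, in percent of the solid substrate charged ("neither" within 2 percentage points) (east / west / neither)
- amount of target at the end, in percent of the solid substrate charged, east
- amount of target at the end, in percent of the solid substrate charged, west

1. Both runs start flat and end straight. Between 2.50 h and 4.00 h theta gains 0.116 /h of the charge and gamma 0.133 /h, and theta's line meets zero at a lag (induction period) of 0.905 h.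

2. In my fast extreme, whatever dissolves is handed on at once, so east, whose partner lies between the two runs, climbs from the start at their mean slope and reaches 15.0%.

3. In my slow extreme, a steady supply piles up first, the rate of target grows with the pile, and target grows as the square of the time. I call take-off time the time at which this square law reaches the whole charge, so that target as a share of the charge is time over take-off time, squared, and I read it from the mean of both runs at 1.50 h: 5.10 h. That gives east 5.54%.

4. East stops sooner than twice the lag, so I commit to the slow figure. West runs longer than twice the lag, on the straight part, and extending the two last readings down to its partner gives me 33.7%.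

The forecast says west, with east 5.2% (3.8% to 7%) and west 33% (29.5% to 35.5%), on the ground that “time matters far more than partner loading”.

The flask gives west, with west at 31.8% and east at 6.04%.

    starting material → intermediate (k = 0.0420 /min)
    partner + intermediate → target (k = 0.0440 /M/min)
    2 intermediate → homo product (k = 5.60 × 10⁻⁴ /M/min)
    solid substrate ⇌ starting material, rate k4*(cs4 - [starting material]) while solid is left; crystals form when [starting material] > cs4 (solubility = 28.0 mM, k = 0.0650 /min)

East holds starting material at 5.55% after 0.600 h and 5.67% after 1.20 h. Carried to the same flask as east read at 40 min, the take-off time of 5.10 h gives 1.71%, where that flask stands at 1.83%.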